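**Retrosynthetic overview**

1. Target ⇐ base-induced vinylogous (1,20) opening of the 5,6-epoxide of ent-lutein: the C6–O bond breaks, H-6′ of the ε ring is lost and every chain double bond shifts (retro).
2. Oxirane ⇐ epoxidase-type oxygen transfer to the β-ring C5=C6 of the complete C40 diacetate, anti to 3-OAc. This is the last ring formed.
3. ent-Lutein ⇐ β-C15 ylide + C10 dialdehyde + ε-C15 ylide (two Wittig reactions).
4. Both C15 units ⇐ one racemic trans-3-hydroxy-α-ionone, split by a lipase. One enantiomer stays an ε ring; the other is isomerised to the β ring.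
5. First ring ⇐ cyclase-type proton-initiated cyclisation of pseudoionone, then hydroxylase-type C3 oxidation. Ring order: one racemic carbocycle closure that feeds both rings, then the oxirane.

Assumption: the SMILES is taken literally, so the 3,5-diol ring is (3R,5S), the cyclohexenol ring is (3S) and both exocyclic double bonds are E. Carotenoid numbering is used throughout (ring C1 = CMe2, C3 = carbinol, C5 = C-methyl carbon, C6 = chain-bearing carbon).

**Step 1**
Reactants: 1 pseudoionone, (3E,5E/Z)-6,10-dimethylundeca-3,5,9-trien-2-one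
Product: 2 (±)-α-ionone, racemic (E)-4-(2,6,6-trimethylcyclohex-2-en-1-yl)but-3-en-2-one
Conditions: 85% H3PO4, toluene, 80 °C; distil
Reagents that add atoms: none
Why: Proton-initiated cation–olefin cyclisation as in the biosynthetic cyclase step (C2 protonation gives the tertiary C1 cation, C5=C6 closes the C1–C6 bond, kinetic loss of H-4 gives the ε-type ring); C6 is left racemic on purpose because it is erased in both halves later.

**Step 2**
Reactants: 2 (±)-α-ionone
Product: 3 (±)-trans-3-hydroxy-α-ionone, 1:1 mixture of (3R,6R) and (3S,6S)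
Conditions: engineered P450 BM3 variant, NADP+ (cat.), glucose dehydrogenase, D-glucose, air, KPi pH 7.5, 25 °C
Reagents that add atoms: dioxygen, O=O
Why: Enzymatic allylic C–H hydroxylation (P450 oxygen rebound), the counterpart of the ring hydroxylase that acts after cyclisation; BM3 variants oxidise the allylic C3 methylene of α-ionone trans to the C6 side chain in either enantiomer, so C3 is racemic (a cis contaminant would be harmless because C6 is erased later).

**Step 3**
Reactants: 3 (±)-trans-3-hydroxy-α-ionone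
Product: 4 (3S,6S)-3-acetoxy-α-ionone; 5 (3R,6R)-3-hydroxy-α-ionone (unreacted enantiomer, separated by chromatography)
Conditions: lipase PS (Burkholderia cepacia), vinyl acetate, MTBE, 30 °C, to 50% conversion
Reagents that add atoms: vinyl acetate, CC(=O)OC=C
Why: Lipase kinetic resolution by irreversible transesterification; by the Kazlauskas model (large side C2/CMe2, medium side vinylic C4) the (3S,6S) enantiomer is acetylated and (3R,6R) is left, which fixes C3 of both future rings and wastes neither enantiomer.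

**Step 4**
Reactants: 5 (3R,6R)-3-hydroxy-α-ionone
Product: 6 (3S)-3-hydroxy-β-ionone, (E)-4-[(4S)-4-hydroxy-2,6,6-trimethylcyclohex-1-en-1-yl]but-3-en-2-one
Conditions: NaOMe (0.3 equiv), MeOH, 50 °C; chromatography, recovered 5 recycled
Reagents that add atoms: none
Why: Base-catalysed prototropic isomerisation through the extended dienolate (removal of γ-H-6) moves the ring double bond into conjugation with the enone; C6 is erased and C3 is untouched (R becomes S only because the CIP ranks of C2 and C4 swap).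

**Step 5**
Reactants: 6 (3S)-3-hydroxy-β-ionone
Product: 7 (1E)-1-[(4S)-4-hydroxy-2,6,6-trimethylcyclohex-1-en-1-yl]-3-methylpenta-1,4-dien-3-ol (both carbinol epimers)
Conditions: vinylMgBr (2.5 equiv), THF, −20 → 0 °C; then H2O
Reagents that add atoms: vinylmagnesium bromide, C=C[Mg]Br
Why: Grignard 1,2-addition to the enone carbonyl (the first equivalent deprotonates the 3-OH); the new carbinol centre forms as both epimers and is destroyed in step 6.

**Step 6**
Reactants: 7 β-ring vinyl carbinol
Product: 8 [(2E,4E)-5-[(4S)-4-hydroxy-2,6,6-trimethylcyclohex-1-en-1-yl]-3-methylpenta-2,4-dien-1-yl]triphenylphosphonium bromide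
Conditions: PPh3·HBr, MeOH, 0 °C → rt
Reagents that add atoms: triphenylphosphine hydrobromide, Br.c1ccc(cc1)P(c1ccccc1)c1ccccc1
Why: SN1′ phosphonium salt formation: HBr ionises the tertiary bis-allylic alcohol to a pentadienyl cation that PPh3 traps at the terminal CH2, while the homoallylic 3-OH is inert.

**Step 7**
Reactants: 8 β-C15 phosphonium bromide; 9 (2E,4E,6E)-2,7-dimethylocta-2,4,6-trienedial (3 equiv)
Product: 11 (3S)-3-hydroxy-12′-apo-β-caroten-12′-al, via β-C15 ylide 10 (not isolated)
Conditions: NaOMe, MeOH–CH2Cl2, −10 °C → rt; then reflux in EtOAc (Z → E)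
Reagents that add atoms: none
Why: Wittig olefination of one aldehyde group of the symmetrical dialdehyde (excess dialdehyde stops it at mono-olefination) forms C11=C12; Z isomers equilibrate thermally to all-E and no stereocentre is touched.

**Step 8**
Reactants: 4 (3S,6S)-3-acetoxy-α-ionone
Product: 12 (1E)-1-[(1S,4S)-4-hydroxy-2,6,6-trimethylcyclohex-2-en-1-yl]-3-methylpenta-1,4-dien-3-ol (both carbinol epimers)
Conditions: vinylMgBr (4 equiv), THF, −20 → 0 °C; then H2O
Reagents that add atoms: vinylmagnesium bromide, C=C[Mg]Br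
Why: Grignard 1,2-addition to the ketone with cleavage of the acetate by the excess reagent; C3 and C6 are untouched and the carbinol centre is inconsequential.

**Step 9**
Reactants: 12 ε-ring vinyl carbinol
Product: 13 [(2E,4E)-5-[(1S,4S)-4-hydroxy-2,6,6-trimethylcyclohex-2-en-1-yl]-3-methylpenta-2,4-dien-1-yl]triphenylphosphonium bromide
Conditions: PPh3·HBr, MeOH, 0 °C
Reagents that add atoms: triphenylphosphine hydrobromide, Br.c1ccc(cc1)P(c1ccccc1)c1ccccc1
Why: The same SN1′ salt formation as step 6; at 0 °C the tertiary bis-allylic carbinol should ionise much faster than the secondary ring allylic alcohol, as required for ε-end C15 Wittig salts.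

**Step 10**
Reactants: 13 ε-C15 phosphonium bromide; 11 (3S)-3-hydroxy-12′-apo-β-caroten-12′-al
Product: 15 ent-lutein, (3S,3′S,6′S)-β,ε-carotene-3,3′-diol (all-E), via ε-C15 ylide 14 (not isolated)
Conditions: NaOMe, MeOH–CH2Cl2, 0 °C → rt; then reflux in heptane–EtOH (Z → E)
Reagents that add atoms: none
Why: The second Wittig olefination (C11′=C12′) completes the C40 skeleton as the enantiomer of natural lutein; all stereocentres are carried in unchanged.

**Step 11**
Reactants: 15 ent-lutein
Product: 16 (3S,3′S,6′S)-β,ε-carotene-3,3′-diyl diacetate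
Conditions: Ac2O, pyridine, DMAP (cat.), rt
Reagents that add atoms: acetic anhydride, CC(=O)OC(C)=O
Why: O-Acetylation of both secondary alcohols removes hydroxyl-directed (syn) epoxidation at either ring and deactivates the ε-ring double bond inductively.

**Step 12**
Reactants: 16 ent-lutein diacetate
Product: 17 (3R,5S,6R,3′S,6′S)-5,6-epoxy-5,6-dihydro-β,ε-carotene-3,3′-diyl diacetate
Conditions: mCPBA (1.05 equiv), CH2Cl2, −20 °C, dark; cold aq. NaHCO3 work-up; chromatography
Reagents that add atoms: 3-chloroperoxybenzoic acid, OOC(=O)c1cccc(Cl)c1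
Why: Prilezhaev epoxidation as the counterpart of the biosynthetic epoxidase: the tetrasubstituted β-ring C5=C6 is the most nucleophilic alkene and the peracid adds mainly anti to 3-OAc (the sense seen in partial syntheses of natural xanthophyll epoxides from their acetates), setting C5 (S) and C6 (R) from C3; the minor syn epoxide is removed.

**Step 13**
Reactants: 17 epoxide diacetate
Product: 19 target, (3S,3′R,5′S,6E,6′E)-4,5′-retro-β,β-carotene-3,3′,5′-triol, via ent-lutein 5,6-epoxide 18 (not isolated)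
Conditions: NaOMe (cat.), MeOH–THF, rt; evaporate; KOtBu (5 equiv), DMSO–THF, 20 °C, Ar, dark; then H2O; equilibrate in warm hexane, HPLC
Reagents that add atoms: none
Why: Proposed new method: after methanolysis of the acetates, KOtBu/DMSO removes the doubly allylic H-6′ of the ε ring (the deprotonation behind the known base isomerisation of lutein to zeaxanthin) to give a 19-centre polyenyl anion with charge at C7 that expels the oxirane C6–O bond in a vinylogous E1cB (1,20) elimination — closest known type: base isomerisation of β,γ-epoxy carbonyl compounds to γ-hydroxy enones — so all chain double bonds shift, C6 and C6′ become sp2, C5 keeps its oxygen with retention (S), C3 and C3′ are untouched, and the 6E,6′E isomer is taken after equilibration.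

**Compound list**

1 | pseudoionone, (3E,5E)-6,10-dimethylundeca-3,5,9-trien-2-one (commercial 5E/5Z mixture) | CC(C)=CCC/C(C)=C/C=C/C(C)=O | starting material
2 | (±)-α-ionone, racemic (6R drawn) | CC(=O)/C=C/[C@H]1C(C)=CCCC1(C)C | intermediate
3 | (±)-trans-3-hydroxy-α-ionone, racemic ((3R,6R) drawn) | CC(=O)/C=C/[C@H]1C(C)=C[C@H](O)CC1(C)C | intermediate
4 | (3S,6S)-3-acetoxy-α-ionone, (1S,4S)-3,5,5-trimethyl-4-[(E)-3-oxobut-1-enyl]cyclohex-2-en-1-yl acetate | CC(=O)/C=C/[C@@H]1C(C)=C[C@@H](OC(C)=O)CC1(C)C | intermediate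
5 | (3R,6R)-3-hydroxy-α-ionone, (E)-4-[(1R,4R)-4-hydroxy-2,6,6-trimethylcyclohex-2-en-1-yl]but-3-en-2-one | CC(=O)/C=C/[C@H]1C(C)=C[C@H](O)CC1(C)C | intermediate
6 | (3S)-3-hydroxy-β-ionone | CC(=O)/C=C/C1=C(C)C[C@H](O)CC1(C)C | intermediate
7 | β-ring vinyl carbinol (carbinol epimers) | C=CC(C)(O)/C=C/C1=C(C)C[C@H](O)CC1(C)C | intermediate
8 | β-C15 phosphonium bromide | [Br-].C(/C=C(C)/C=C/C1=C(C)C[C@H](O)CC1(C)C)[P+](c1ccccc1)(c1ccccc1)c1ccccc1 | intermediate
9 | (2E,4E,6E)-2,7-dimethylocta-2,4,6-trienedial | O=C/C(C)=C/C=C/C=C(C)/C=O | starting material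
10 | β-C15 ylide | [CH-](/C=C(C)/C=C/C1=C(C)C[C@H](O)CC1(C)C)[P+](c1ccccc1)(c1ccccc1)c1ccccc1 | intermediate
11 | (3S)-3-hydroxy-12′-apo-β-caroten-12′-al, (2E,4E,6E,8E,10E,12E)-13-[(4S)-4-hydroxy-2,6,6-trimethylcyclohex-1-en-1-yl]-2,7,11-trimethyltrideca-2,4,6,8,10,12-hexaenal | O=C/C(C)=C/C=C/C=C(C)/C=C/C=C(C)/C=C/C1=C(C)C[C@H](O)CC1(C)C | intermediate
12 | ε-ring vinyl carbinol (carbinol epimers) | C=CC(C)(O)/C=C/[C@@H]1C(C)=C[C@@H](O)CC1(C)C | intermediate
13 | ε-C15 phosphonium bromide | [Br-].C(/C=C(C)/C=C/[C@@H]1C(C)=C[C@@H](O)CC1(C)C)[P+](c1ccccc1)(c1ccccc1)c1ccccc1 | intermediate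
14 | ε-C15 ylide | [CH-](/C=C(C)/C=C/[C@@H]1C(C)=C[C@@H](O)CC1(C)C)[P+](c1ccccc1)(c1ccccc1)c1ccccc1 | intermediate
15 | ent-lutein, (3S,3′S,6′S)-β,ε-carotene-3,3′-diol | CC1(C)C[C@@H](O)CC(C)=C1/C=C/C(C)=C/C=C/C(C)=C/C=C/C=C(C)/C=C/C=C(C)/C=C/[C@@H]1C(C)=C[C@@H](O)CC1(C)C | intermediate
16 | ent-lutein diacetate | CC1(C)C[C@@H](OC(C)=O)CC(C)=C1/C=C/C(C)=C/C=C/C(C)=C/C=C/C=C(C)/C=C/C=C(C)/C=C/[C@@H]1C(C)=C[C@@H](OC(C)=O)CC1(C)C | intermediate
17 | (3R,5S,6R,3′S,6′S)-5,6-epoxy-5,6-dihydro-β,ε-carotene-3,3′-diyl diacetate | CC1(C)C[C@@H](OC(C)=O)C[C@]2(C)O[C@]12/C=C/C(C)=C/C=C/C(C)=C/C=C/C=C(C)/C=C/C=C(C)/C=C/[C@@H]1C(C)=C[C@@H](OC(C)=O)CC1(C)C | intermediate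
18 | ent-lutein 5,6-epoxide, (3R,5S,6R,3′S,6′S)-5,6-epoxy-5,6-dihydro-β,ε-carotene-3,3′-diol | CC1(C)C[C@@H](O)C[C@]2(C)O[C@]12/C=C/C(C)=C/C=C/C(C)=C/C=C/C=C(C)/C=C/C=C(C)/C=C/[C@@H]1C(C)=C[C@@H](O)CC1(C)C | intermediate
19 | (3S,3′R,5′S,6E,6′E)-4,5′-retro-β,β-carotene-3,3′,5′-triol (unprimed = cyclohexenol ring from the ε ring; primed = 3,5-diol ring from the epoxidised β ring) | CC1=C[C@@H](O)CC(C)(C)\C1=C/C=C(C)/C=C/C=C(C)/C=C/C=C/C(C)=C/C=C/C(C)=C/C=C1\C(C)(C)C[C@@H](O)C[C@]1(C)O | target

**Totals**

Total steps: 13. Longest linear sequence: 11 (steps 1–7, then 10–13).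

**Three steps most likely to fail**

Step 2 (enzymatic C3 hydroxylation; regioselectivity and productivity on scale). The fallback is a chemical allylic oxidation on the protected ketone; it sets out from 2 and comes back at 3. Compound 2 is ketalised (ethylene glycol, HC(OEt)3, cat. PPTS) to α-ionone ethylene ketal F1. Allylic oxidation (t-BuOOH, cat. Rh2(cap)4) gives 3-oxo-α-ionone ethylene ketal F2. NaBH4/CeCl3 reduction and chromatographic removal of the cis alcohol give trans-3-hydroxy-α-ionone ethylene ketal F3. PPTS in wet acetone removes the ketal and returns 3.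

Step 12 (site and face selectivity of the epoxidation on the full polyene, over-oxidation, furanoid rearrangement). The fallback closes the oxirane before the ε ring and the full chain exist; it sets out from 11 and comes back at 18, replacing steps 10–12. Compound 11 is acetylated (Ac2O, pyridine) to (3S)-3-acetoxy-12′-apo-β-caroten-12′-al F4. mCPBA epoxidation and separation of the syn isomer give (3R,5S,6R)-3-acetoxy-5,6-epoxy-5,6-dihydro-12′-apo-β-caroten-12′-al F5. A Wittig reaction of F5 with 13 (excess NaOMe in MeOH, which also removes the acetate) gives 18, which enters step 13 at the KOtBu/DMSO stage.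

Step 13 (the anion may not form cleanly, may reprotonate to the β-ring isomer, or the product may isomerise further in strong base). The fallback switches to a cationic, biosynthesis-type opening; it sets out from 18 and comes back at 19. Compound 18 is treated with TMSOTf (3.5 equiv) and 2,6-lutidine, then DBU, in toluene at −78 → 0 °C. This silylates both hydroxyls, activates the oxirane oxygen, ionises C6–O to the polyenyl cation and removes H-6′ (a vinylogous epoxide-to-allyl-silyl-ether isomerisation), giving the tris(trimethylsilyl) ether of 19 F6. K2CO3 in MeOH then removes the silyl groups and returns 19.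

**Further compounds**

F1 | step 2 | α-ionone ethylene ketal, racemic (6R drawn) | CC1(/C=C/[C@H]2C(C)=CCCC2(C)C)OCCO1
F2 | step 2 | 3-oxo-α-ionone ethylene ketal, racemic (6R drawn) | CC1(/C=C/[C@H]2C(C)=CC(=O)CC2(C)C)OCCO1
F3 | step 2 | trans-3-hydroxy-α-ionone ethylene ketal, racemic ((3R,6R) drawn) | CC1(/C=C/[C@H]2C(C)=C[C@H](O)CC2(C)C)OCCO1
F4 | step 12 | (3S)-3-acetoxy-12′-apo-β-caroten-12′-al | O=C/C(C)=C/C=C/C=C(C)/C=C/C=C(C)/C=C/C1=C(C)C[C@H](OC(C)=O)CC1(C)C
F5 | step 12 | (3R,5S,6R)-3-acetoxy-5,6-epoxy-5,6-dihydro-12′-apo-β-caroten-12′-al | O=C/C(C)=C/C=C/C=C(C)/C=C/C=C(C)/C=C/[C@]12O[C@@]1(C)C[C@H](OC(C)=O)CC2(C)C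
F6 | step 13 | tris(trimethylsilyl) ether of 19 | CC1=C[C@@H](O[Si](C)(C)C)CC(C)(C)\C1=C/C=C(C)/C=C/C=C(C)/C=C/C=C/C(C)=C/C=C/C(C)=C/C=C1\C(C)(C)C[C@@H](O[Si](C)(C)C)C[C@]1(C)O[Si](C)(C)C
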